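**Plan**

- Retrosynthesis: the free phenol and the C7 methyl ether go back to a MOM ether and a silyl group at C7. Ring A is then cut at C3a–C7a, C4–C5 and C6–C7, after which the ynol ether bond O1–C7a and the C2–C3 bond are cut.
- Enabling feature: the six carbons of ring A are three adjacent pairs, C7a–C7, C3a–C4 and C5–C6. The first two are already joined through O1–C2–C3 of the dihydrofuran ring and the third carries the hydroxypropenyl chain, so ring A with its fused ring is a 1,6-diyne plus an alkyne.
- Forward: propargylation of protected syringaldehyde makes C2–C3; the alkoxide is turned into a silyl-capped ynol ether (C7a and C7 from trichloroethylene); one rhodium-catalysed [2+2+2] cycloaddition with a protected pentenynol then closes the dihydrofuran and benzene rings together.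
- End game: silicon at C7 is oxidised to the phenol, which is methylated, and the MOM group is removed.
- Stereochemistry: C3 comes from an (S)-propargylic mesylate (asymmetric transfer hydrogenation) and is transferred with inversion; C2 follows from the anti selectivity of the allenylzinc addition; the E alkene is bought.

Key step: step 11

Remark: the C3 hydroxymethyl oxygen carries a triisopropylsilyl group from the start, because a smaller silyl group could migrate to the neighbouring potassium alkoxide in step 7; (triisopropylsilyloxy)acetaldehyde is taken as a catalogue reagent.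

**Route**

Step 1
Reactants: 1 syringaldehyde
Product: 2 3,5-dimethoxy-4-(methoxymethoxy)benzaldehyde
Conditions: MOMCl, iPr2NEt, CH2Cl2, 0 °C → rt
Reagents that add atoms: chloromethyl methyl ether, COCCl
Why: Williamson-type O-alkylation of the acidic para-formyl phenol gives the MOM acetal, which is inert to the organozinc, potassium hydride, butyllithium, fluoride and peroxide used later.

Step 2
Reactants: 3 (triisopropylsilyloxy)acetaldehyde; 4 trimethylsilylacetylene
Product: 6 rac-1-(triisopropylsilyloxy)-4-(trimethylsilyl)but-3-yn-2-ol, via lithium (trimethylsilyl)acetylide 5 (not isolated)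
Conditions: 4, n-BuLi, THF, −78 °C; then 3, −78 → 0 °C
Reagents that add atoms: n-butyllithium, [Li]CCCC (its lithium is held only in 5)
Why: 1,2-addition of a lithium acetylide to an unhindered aldehyde; the racemate suffices because the carbinol is oxidised in the next step.

Step 3
Reactants: 6 rac-1-(triisopropylsilyloxy)-4-(trimethylsilyl)but-3-yn-2-ol
Product: 7 1-(triisopropylsilyloxy)-4-(trimethylsilyl)but-3-yn-2-one
Conditions: Dess–Martin periodinane, CH2Cl2, 0 °C → rt
Reagents that add atoms: none
Why: Dess–Martin oxidation of a secondary propargylic alcohol to the ynone runs under near-neutral conditions that leave the C-silyl and O-silyl groups alone.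

Step 4
Reactants: 7 1-(triisopropylsilyloxy)-4-(trimethylsilyl)but-3-yn-2-one
Product: 8 (S)-1-(triisopropylsilyloxy)-4-(trimethylsilyl)but-3-yn-2-ol
Conditions: Ru[(R,R)-TsDPEN](p-cymene) (2 mol%), iPrOH, rt
Reagents that add atoms: none
Why: Noyori asymmetric transfer hydrogenation of alkynyl ketones, in which the alkyne takes the place of the aryl group of an aryl ketone, so the (R,R) catalyst should deliver hydride to the face that gives the (S)-carbinol (S because CH2OSi outranks the alkyne).

Step 5
Reactants: 8 (S)-1-(triisopropylsilyloxy)-4-(trimethylsilyl)but-3-yn-2-ol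
Product: 9 (S)-1-(triisopropylsilyloxy)-4-(trimethylsilyl)but-3-yn-2-yl methanesulfonate
Conditions: MsCl, Et3N, CH2Cl2, −78 → 0 °C
Reagents that add atoms: methanesulfonyl chloride, CS(=O)(=O)Cl
Why: O-sulfonylation (mesylation) does not touch the stereocentre and supplies the leaving group for palladium.

Step 6
Reactants: 2 3,5-dimethoxy-4-(methoxymethoxy)benzaldehyde; 9 (S)-1-(triisopropylsilyloxy)-4-(trimethylsilyl)but-3-yn-2-yl methanesulfonate
Product: 11 (1S,2R)-1-[3,5-dimethoxy-4-(methoxymethoxy)phenyl]-2-[(triisopropylsilyloxy)methyl]-4-(trimethylsilyl)but-3-yn-1-ol, via allenyl(ethyl)zinc 10 (not isolated)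
Conditions: Pd(OAc)2 (5 mol%), PPh3 (5 mol%), Et2Zn (3 equiv), THF, −78 → −20 °C
Reagents that add atoms: diethylzinc, CC[Zn]CC (its ethylzinc unit is held only in 10)
Why: Marshall propargylation, in which zerovalent palladium displaces the mesylate anti (SN2′), transmetalation to zinc keeps the allene axis, and SE2′ addition through a closed six-membered transition state turns the axis into the 2R centre (net inversion) and, with the aryl group equatorial, gives the anti 1S carbinol; any syn isomer is removed by chromatography.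

Step 7
Reactants: 11 (1S,2R)-1-[3,5-dimethoxy-4-(methoxymethoxy)phenyl]-2-[(triisopropylsilyloxy)methyl]-4-(trimethylsilyl)but-3-yn-1-ol; 12 trichloroethylene
Product: 13 (E)-1,2-dichlorovinyl ether of 11
Conditions: KH, THF, 0 °C; then Cl2C=CHCl, −50 °C → rt
Reagents that add atoms: none
Why: Alkoxide addition to dichloroacetylene generated in the flask (the dichlorovinyl ether route to ynol ethers) is an anti addition that gives the E ether; the stereocentres carry no acidic hydrogen under these conditions.

Step 8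
Reactants: 13 (E)-1,2-dichlorovinyl ether of 11
Product: 16 (1S,2R)-configured diisopropyl(isopropoxy)silyl ynol ether with C-trimethylsilyl alkyne, via lithium alkynyl ether 14 (not isolated), via alkynyl(chloro)diisopropylsilane 15 (not isolated)
Conditions: n-BuLi (2.4 equiv), THF, −78 °C; added to iPr2SiCl2 (3 equiv), −78 → 0 °C; then iPrOH, Et3N, DMAP (cat.), 0 °C → rt
Reagents that add atoms: n-butyllithium, [Li]CCCC (its lithium is held only in 14); dichlorodiisopropylsilane, CC(C)[Si](Cl)(Cl)C(C)C; propan-2-ol, CC(C)O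
Why: Dehydrochlorination and chlorine–lithium exchange give the lithium alkynyl ether, which is C-silylated once by the excess hindered dichlorosilane (acetylide silylation), and alcoholysis caps the remaining Si–Cl bond.

Step 9
Reactants: 16 (1S,2R)-configured diisopropyl(isopropoxy)silyl ynol ether with C-trimethylsilyl alkyne
Product: 17 [(1S,2R)-1-[3,5-dimethoxy-4-(methoxymethoxy)phenyl]-2-[(triisopropylsilyloxy)methyl]but-3-yn-1-yl]oxyethynyl-diisopropyl(isopropoxy)silane
Conditions: K2CO3 (cat.), MeOH/THF, 0 °C → rt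
Reagents that add atoms: none
Why: Base-catalysed methanolysis (protodesilylation) cleaves only the unhindered C–SiMe3 bond, since the diisopropyl(isopropoxy)silyl alkyne is shielded like a triisopropylsilyl alkyne and ynol ethers tolerate base.

Step 10
Reactants: 18 (E)-pent-2-en-4-yn-1-ol
Product: 19 (E)-tert-butyldimethyl(pent-2-en-4-yn-1-yloxy)silane
Conditions: TBSCl, imidazole, DMF, rt
Reagents that add atoms: tert-butyldimethylsilyl chloride, CC(C)(C)[Si](C)(C)Cl
Why: Standard O-silylation of a primary allylic alcohol; the E alkene is carried through unchanged.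

Step 11
Reactants: 17 the diyne of step 9; 19 (E)-tert-butyldimethyl(pent-2-en-4-yn-1-yloxy)silane
Product: 20 (2S,3R)-5-[(E)-3-(tert-butyldimethylsilyloxy)prop-1-enyl]-7-[diisopropyl(isopropoxy)silyl]-2-[3,5-dimethoxy-4-(methoxymethoxy)phenyl]-3-[(triisopropylsilyloxy)methyl]-2,3-dihydrobenzofuran
Conditions: [Rh(cod)2]BF4 (5 mol%), rac-BINAP (5 mol%), activated with H2; 19 (3 equiv), CH2Cl2, rt, slow addition of 17
Reagents that add atoms: none
Why: Oxidative coupling of the two tethered alkynes on cationic monovalent rhodium gives a bicyclic rhodacyclopentadiene (C3a–C7a), the alkyne of 19 then inserts, and reductive elimination completes C4–C5 and C6–C7 and releases the catalyst. The closest known reaction type is the rhodium-catalysed [2+2+2] cycloaddition of heteroatom-tethered 1,6-diynes with terminal alkynes (ynamide diynes to indolines, aryl ynol ether diynes to benzofurans); the silyl-capped alkyl ynol ether is a new substrate of that class. The dihydrofuran ring closes as the five-membered ring fused to the metallacycle when the 1,6-diyne couples, and ring A closes by insertion of the third alkyne followed by carbon–carbon reductive elimination, all six of its carbons being former alkyne carbons. No stereocentre is formed, and C2 and C3 are spectators under these neutral conditions. The step needs regiocontrol (chain at C5, not C6) and chemoselectivity (alkyne rather than alkene of 19, crossed rather than homo-trimer): the bulky silyl group on the rhodium-bound carbon should force the substituted alkyne carbon of 19 to bond to C4, away from silicon; the alkene of 19 is a far poorer insertion partner than its terminal alkyne; and the intramolecular first coupling with excess 19 favours the crossed product. Room temperature is kept because benzylic alkynyl ethers can rearrange sigmatropically on heating.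

Step 12
Reactants: 20 the 7-silyl dihydrobenzofuran of step 11
Product: 21 (2S,3R)-2-[3,5-dimethoxy-4-(methoxymethoxy)phenyl]-3-(hydroxymethyl)-5-[(E)-3-hydroxyprop-1-enyl]-2,3-dihydrobenzofuran-7-ol
Conditions: TBAF (5 equiv), KHCO3, 30% H2O2, THF/MeOH, 0 → 45 °C
Reagents that add atoms: hydrogen peroxide, OO
Why: Tamao–Fleming oxidation, in which fluoride activates the alkoxysilane, hydroperoxide adds to silicon and the aryl group migrates to oxygen so that the C7–O bond forms at the ipso carbon; the same fluoride cleaves both silyl ethers, and basic peroxide does not epoxidise the electron-rich alkene.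

Step 13
Reactants: 21 the 7-hydroxy compound of step 12
Product: 22 (2S,3R)-2-[3,5-dimethoxy-4-(methoxymethoxy)phenyl]-3-(hydroxymethyl)-5-[(E)-3-hydroxyprop-1-enyl]-7-methoxy-2,3-dihydrobenzofuran
Conditions: MeI, K2CO3, acetone, rt → 40 °C
Reagents that add atoms: iodomethane, CI
Why: Williamson O-methylation; carbonate deprotonates only the single free phenol, so the two primary alcohols stay unmethylated.

Step 14
Reactants: 22 the MOM ether of step 13
Product: 24 (2S,3R)-2-(4-hydroxy-3,5-dimethoxyphenyl)-3-(hydroxymethyl)-5-[(E)-3-hydroxyprop-1-enyl]-7-methoxy-2,3-dihydrobenzofuran, via tris(trimethylsilyl) ether 23 (not isolated)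
Conditions: TMSOTf (6 equiv), 2,2′-bipyridyl (9 equiv), CH2Cl2/MeCN, 0 °C → rt; then H2O, rt
Reagents that add atoms: trimethylsilyl trifluoromethanesulfonate, C[Si](C)(C)OS(=O)(=O)C(F)(F)F (its silyl groups are held only in 23)
Why: Silyl triflate–bipyridyl acetal exchange converts the aryl MOM ether into an aryl silyl ether under buffered, non-protic conditions, the two alcohols being silylated only transiently, and water then hydrolyses all three trimethylsilyl ethers, which avoids the protic acid that would ionise the electron-rich allylic alcohol.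

**Compound list**

1 | syringaldehyde (4-hydroxy-3,5-dimethoxybenzaldehyde) | COc1cc(C=O)cc(OC)c1O | starting material
2 | 3,5-dimethoxy-4-(methoxymethoxy)benzaldehyde | COCOc1c(OC)cc(C=O)cc1OC | intermediate
3 | (triisopropylsilyloxy)acetaldehyde | CC(C)[Si](OCC=O)(C(C)C)C(C)C | starting material
4 | trimethylsilylacetylene | C#C[Si](C)(C)C | starting material
5 | lithium (trimethylsilyl)acetylide | [Li]C#C[Si](C)(C)C | intermediate
6 | rac-1-(triisopropylsilyloxy)-4-(trimethylsilyl)but-3-yn-2-ol | CC(C)[Si](OCC(O)C#C[Si](C)(C)C)(C(C)C)C(C)C | intermediate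
7 | 1-(triisopropylsilyloxy)-4-(trimethylsilyl)but-3-yn-2-one | CC(C)[Si](OCC(=O)C#C[Si](C)(C)C)(C(C)C)C(C)C | intermediate
8 | (S)-1-(triisopropylsilyloxy)-4-(trimethylsilyl)but-3-yn-2-ol | CC(C)[Si](OC[C@@H](O)C#C[Si](C)(C)C)(C(C)C)C(C)C | intermediate
9 | (S)-1-(triisopropylsilyloxy)-4-(trimethylsilyl)but-3-yn-2-yl methanesulfonate | CC(C)[Si](OC[C@@H](OS(C)(=O)=O)C#C[Si](C)(C)C)(C(C)C)C(C)C | intermediate
10 | ethyl[(aS)-4-(triisopropylsilyloxy)-1-(trimethylsilyl)buta-1,2-dien-1-yl]zinc | CC[Zn]C([Si](C)(C)C)=[C@@]=C([H])CO[Si](C(C)C)(C(C)C)C(C)C | intermediate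
11 | (1S,2R)-1-[3,5-dimethoxy-4-(methoxymethoxy)phenyl]-2-[(triisopropylsilyloxy)methyl]-4-(trimethylsilyl)but-3-yn-1-ol (anti) | COc1cc([C@@H](O)[C@@H](CO[Si](C(C)C)(C(C)C)C(C)C)C#C[Si](C)(C)C)cc(OC)c1OCOC | intermediate
12 | trichloroethylene | ClC=C(Cl)Cl | starting material
13 | (E)-1,2-dichlorovinyl ether of 11, (1S,2R) | COc1cc([C@@H](O/C(Cl)=C\Cl)[C@@H](CO[Si](C(C)C)(C(C)C)C(C)C)C#C[Si](C)(C)C)cc(OC)c1OCOC | intermediate
14 | lithium alkynyl ether of 11, (1S,2R) | COc1cc([C@@H](OC#C[Li])[C@@H](CO[Si](C(C)C)(C(C)C)C(C)C)C#C[Si](C)(C)C)cc(OC)c1OCOC | intermediate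
15 | chloro(diisopropyl)silylethynyl ether of 11, (1S,2R) | COc1cc([C@@H](OC#C[Si](Cl)(C(C)C)C(C)C)[C@@H](CO[Si](C(C)C)(C(C)C)C(C)C)C#C[Si](C)(C)C)cc(OC)c1OCOC | intermediate
16 | diisopropyl(isopropoxy)silylethynyl ether of 11, (1S,2R), C-trimethylsilyl alkyne retained | COc1cc([C@@H](OC#C[Si](OC(C)C)(C(C)C)C(C)C)[C@@H](CO[Si](C(C)C)(C(C)C)C(C)C)C#C[Si](C)(C)C)cc(OC)c1OCOC | intermediate
17 | [(1S,2R)-1-[3,5-dimethoxy-4-(methoxymethoxy)phenyl]-2-[(triisopropylsilyloxy)methyl]but-3-yn-1-yl]oxyethynyl-diisopropyl(isopropoxy)silane (diyne) | COc1cc([C@@H](OC#C[Si](OC(C)C)(C(C)C)C(C)C)[C@@H](CO[Si](C(C)C)(C(C)C)C(C)C)C#C)cc(OC)c1OCOC | intermediate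
18 | (E)-pent-2-en-4-yn-1-ol | C#C/C=C/CO | starting material
19 | (E)-tert-butyldimethyl(pent-2-en-4-yn-1-yloxy)silane | C#C/C=C/CO[Si](C)(C)C(C)(C)C | intermediate
20 | (2S,3R)-5-[(E)-3-(tert-butyldimethylsilyloxy)prop-1-enyl]-7-[diisopropyl(isopropoxy)silyl]-2-[3,5-dimethoxy-4-(methoxymethoxy)phenyl]-3-[(triisopropylsilyloxy)methyl]-2,3-dihydrobenzofuran | COc1cc([C@H]2Oc3c([Si](OC(C)C)(C(C)C)C(C)C)cc(/C=C/CO[Si](C)(C)C(C)(C)C)cc3[C@@H]2CO[Si](C(C)C)(C(C)C)C(C)C)cc(OC)c1OCOC | intermediate
21 | (2S,3R)-2-[3,5-dimethoxy-4-(methoxymethoxy)phenyl]-3-(hydroxymethyl)-5-[(E)-3-hydroxyprop-1-enyl]-2,3-dihydrobenzofuran-7-ol | COc1cc([C@H]2Oc3c(O)cc(/C=C/CO)cc3[C@@H]2CO)cc(OC)c1OCOC | intermediate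
22 | (2S,3R)-2-[3,5-dimethoxy-4-(methoxymethoxy)phenyl]-3-(hydroxymethyl)-5-[(E)-3-hydroxyprop-1-enyl]-7-methoxy-2,3-dihydrobenzofuran | COc1cc([C@H]2Oc3c(OC)cc(/C=C/CO)cc3[C@@H]2CO)cc(OC)c1OCOC | intermediate
23 | tris(trimethylsilyl) ether of 24 (aryl and both alkyl oxygens silylated) | COc1cc([C@H]2Oc3c(OC)cc(/C=C/CO[Si](C)(C)C)cc3[C@@H]2CO[Si](C)(C)C)cc(OC)c1O[Si](C)(C)C | intermediate
24 | (2S,3R)-2-(4-hydroxy-3,5-dimethoxyphenyl)-3-(hydroxymethyl)-5-[(E)-3-hydroxyprop-1-enyl]-7-methoxy-2,3-dihydrobenzofuran (CNP0191372.1) | COc1cc([C@H]2Oc3c(OC)cc(/C=C/CO)cc3[C@@H]2CO)cc(OC)c1O | target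

**Count and risks**

Total steps: 14. Longest linear sequence: 12 steps (steps 2–9 and 11–14, from 3 and 4).

Steps most likely to fail:

1. Step 11. The conjugated enyne may be drained by rhodium-catalysed self-oligomerisation or engage through its alkene, so that the crossed trimer forms inefficiently or with mixed orientation. The fallback changes the third component and builds the side chain afterwards. It sets out from 17 and rejoins the route at 22. Cyclotrimerisation of 17 with the simple monoalkyne tert-butyldimethyl(prop-2-ynyloxy)silane (bought) under the conditions of step 11 should give (2S,3R)-5-[(tert-butyldimethylsilyloxy)methyl]-7-[diisopropyl(isopropoxy)silyl]-2-[3,5-dimethoxy-4-(methoxymethoxy)phenyl]-3-[(triisopropylsilyloxy)methyl]-2,3-dihydrobenzofuran F1. Fluoride and peroxide as in step 12 should give (2S,3R)-2-[3,5-dimethoxy-4-(methoxymethoxy)phenyl]-3,5-bis(hydroxymethyl)-2,3-dihydrobenzofuran-7-ol F2. MeI and K2CO3 give its 7-methyl ether F3. MnO2 in CH2Cl2 oxidises only the benzylic alcohol, to the 5-carbaldehyde F4. Wittig olefination with Ph3P=CHCO2Et gives the ethyl (E)-propenoate F5, and DIBAL-H at −78 °C reduces the ester to the allylic alcohol 22.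

2. Step 7. Silyl transfer to the potassium alkoxide, from the C-silyl alkyne or from the neighbouring silyl ether, may compete with capture by dichloroacetylene. The fallback avoids the alkoxide altogether. It sets out from 11 and rejoins at 16. Formylation with acetic formic anhydride and pyridine gives the formate ester of 11 F6. Dibromomethylenation of the formate carbonyl with CBr4 and PPh3 gives the 2,2-dibromovinyl ether of 11 F7. n-BuLi (2 equiv, −78 °C) converts this by elimination and bromine–lithium exchange into the same lithium alkynyl ether 14, which is quenched as in step 8 to give 16.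

3. Step 14. The silyl triflate may ionise the electron-rich allylic C–O bond, leading to substitution or oligomerisation of the side chain before the hindered aryl acetal has exchanged. The fallback lowers the electron density of the side chain before deprotection. It sets out from 22 and rejoins at 24. MnO2 oxidises only the allylic alcohol to the (E)-propenal of 22 F8. Dilute HCl in THF/MeOH then removes the MOM group without risk to the deactivated enal, giving the (E)-propenal of 24 F9. Luche reduction (NaBH4, CeCl3·7H2O, MeOH, 0 °C) returns the allylic alcohol 24.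

**Further compounds**

F1 | step 11 | (2S,3R)-5-[(tert-butyldimethylsilyloxy)methyl]-7-[diisopropyl(isopropoxy)silyl]-2-[3,5-dimethoxy-4-(methoxymethoxy)phenyl]-3-[(triisopropylsilyloxy)methyl]-2,3-dihydrobenzofuran | COc1cc([C@H]2Oc3c([Si](OC(C)C)(C(C)C)C(C)C)cc(CO[Si](C)(C)C(C)(C)C)cc3[C@@H]2CO[Si](C(C)C)(C(C)C)C(C)C)cc(OC)c1OCOC
F2 | step 11 | (2S,3R)-2-[3,5-dimethoxy-4-(methoxymethoxy)phenyl]-3,5-bis(hydroxymethyl)-2,3-dihydrobenzofuran-7-ol | COc1cc([C@H]2Oc3c(O)cc(CO)cc3[C@@H]2CO)cc(OC)c1OCOC
F3 | step 11 | (2S,3R)-2-[3,5-dimethoxy-4-(methoxymethoxy)phenyl]-3,5-bis(hydroxymethyl)-7-methoxy-2,3-dihydrobenzofuran | COc1cc([C@H]2Oc3c(OC)cc(CO)cc3[C@@H]2CO)cc(OC)c1OCOC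
F4 | step 11 | (2S,3R)-2-[3,5-dimethoxy-4-(methoxymethoxy)phenyl]-3-(hydroxymethyl)-7-methoxy-2,3-dihydrobenzofuran-5-carbaldehyde | COc1cc([C@H]2Oc3c(OC)cc(C=O)cc3[C@@H]2CO)cc(OC)c1OCOC
F5 | step 11 | ethyl (E)-3-[(2S,3R)-2-[3,5-dimethoxy-4-(methoxymethoxy)phenyl]-3-(hydroxymethyl)-7-methoxy-2,3-dihydrobenzofuran-5-yl]prop-2-enoate | COc1cc([C@H]2Oc3c(OC)cc(/C=C/C(=O)OCC)cc3[C@@H]2CO)cc(OC)c1OCOC
F6 | step 7 | formate ester of 11, (1S,2R) | COc1cc([C@@H](OC=O)[C@@H](CO[Si](C(C)C)(C(C)C)C(C)C)C#C[Si](C)(C)C)cc(OC)c1OCOC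
F7 | step 7 | 2,2-dibromovinyl ether of 11, (1S,2R) | COc1cc([C@@H](OC=C(Br)Br)[C@@H](CO[Si](C(C)C)(C(C)C)C(C)C)C#C[Si](C)(C)C)cc(OC)c1OCOC
F8 | step 14 | (E)-3-[(2S,3R)-2-[3,5-dimethoxy-4-(methoxymethoxy)phenyl]-3-(hydroxymethyl)-7-methoxy-2,3-dihydrobenzofuran-5-yl]prop-2-enal | COc1cc([C@H]2Oc3c(OC)cc(/C=C/C=O)cc3[C@@H]2CO)cc(OC)c1OCOC
F9 | step 14 | (E)-3-[(2S,3R)-2-(4-hydroxy-3,5-dimethoxyphenyl)-3-(hydroxymethyl)-7-methoxy-2,3-dihydrobenzofuran-5-yl]prop-2-enal | COc1cc([C@H]2Oc3c(OC)cc(/C=C/C=O)cc3[C@@H]2CO)cc(OC)c1O
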